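The impurity cannot take more initiator than there is impurity, yet a share read from the starting rates can ask exactly that.

| flask | free monomer | transfer agent | initiator | impurity | time |
|---|---|---|---|---|---|
| Thursday's | 0.36 M | 3.60 mM | 19 mM | 6.1 mM | 2.5 h |
| Tuesday's | 1.5 M | 3.60 mM | 19 mM | 6.1 mM | 2.5 h |

    free monomer + initiator → living end + monomer in chains (k1 = 0.0108 L mol⁻¹ s⁻¹)
    free monomer + living end → monomer in chains + living end, rate k2*[living end]*[free monomer] (k2 = 0.0416 L mol⁻¹ s⁻¹)
    living end + transfer agent → dead chain (k3 = 0.0674 L mol⁻¹ s⁻¹)
    initiator + impurity → spent initiator (k4 = 0.492 L mol⁻¹ s⁻¹)

- the average divides the monomer in chains by the number of chains begun, living and dead together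
- run time (Thursday's): 2.5 h

1. which of the two ends with the longer chains by the average number of monomer units in a chain (chains begun, living or dead) ("neither" if they lie within 10%) (Thursday's / Tuesday's / neither)
2. average number of monomer units in a chain (chains begun, living or dead) at the end, Thursday's
3. average number of monomer units in a chain (chains begun, living or dead) at the end, Tuesday's

The chain length here is monomer in chains over chains begun, and each chain begun, living or later dead, has used one initiator in the step with free monomer. So we need the fraction of the initiator charge that reaches free monomer, and we try two ways on Thursday's flask. At the start its free monomer takes initiator 1.30 times as fast as its impurity does, which gives chains 0.564 of the charge and the impurity the other 0.436. From the other end, the impurity amounts to i = 0.321 of the initiator charge, so if it were all consumed, chains would get 0.679. The two part, and the first cheats: by keeping the impurity at its charge, it hands the impurity more initiator than the 0.321 it can take.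

To join the ends we let the impurity fall and hold the free monomer at its charge, a rough step: on Thursday's the half-life of initiator by impurity, 0.064 h, is shorter than 0.244 h, the half-life of free monomer by step 2 with the whole initiator charge counted as living ends. Let x be the fraction of impurity left, and b the starting constant times the free monomer charge, over the impurity constant times the initiator charge. The moment-by-moment share then integrates to f = b ln(1/x), while counting the impurity consumed gives f = 1 − i(1 − x). Thursday's b is 0.416 and Tuesday's 1.73. Substituting back and forth gives 0.734 for Thursday's and 0.873 for Tuesday's. This f is the chain yield, the fraction of the initiator charge that begins a chain, usually called the initiator efficiency.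

We count the transfer agent as consumed, one living end each, since Thursday's 13.9 mM of chains begun outnumber its 3.60 mM of transfer agent, and the 10.3 mM of living ends that remain give the transfer agent a half-life of 0.276 h, shorter than the run. The remaining living ends then leave 2.08% of the free monomer on Thursday's and 0.772% on Tuesday's. Our lengths are 25.3 and 89.7, so Tuesday's is longer.

The forecast names Tuesday's, with 25.6 and 90, on the ground that “Tuesday's roughly fourfold monomer charge gives much longer chains”.

The simulation gives 25.6 for Thursday's and 90.0 for Tuesday's, so Tuesday's ends longer.

At 2.50 h, Thursday's still holds 1.9% of its free monomer and Tuesday's 0.69%, with initiator at 0% and 0%. With the yields held, converting that remainder gives 25.8 and 90.4; the flasks at 25.0 h show 26.1 and 90.7.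

For Tuesday's recipe with 0.032 M of initiator, b becomes 1.03 and i becomes 0.191, so the yield is 0.890 and the length 52.7. That flask gives 52.9.

The numbers of this flask were chosen freely; no experiment stands behind them.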